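The bicyclo[3.1.0]hexane core (cyclopentane C1–C5 fused to cyclopropane C1–C5–C6, methyl on bridgehead C1, aryl on C2, C6 an unsubstituted CH2) is traced back to the six carbons of one benzene ring, that of a 3-aryl-5-methylphenol. Irradiating its para-C-protonated form in triflic acid should make the C1–C2 and C5–C6 bonds in a single operation, closing cyclopentenone and cyclopropane and giving the 2-aryl-1-methylbicyclo[3.1.0]hex-2-en-4-one. The precursor is a biaryl phenol whose second ring carries its oxygen as a mesylate, so that only the phenol ring is protonated and excited. Resolution, cuprate methylation at C2 anti to C6, Wolff–Kishner reduction with loss of the mesylate, and dibromination finish the route.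

Key step: step 3

Remark (numbering): in every name the bicycle is numbered as in the target (C1 methyl-bearing bridgehead, C2 aryl-bearing carbon, C4 carbonyl carbon where present, C5 CH bridgehead, C6 cyclopropane CH2).
Remark (assumption): which fraction of the step 4 separation is the (1S,5R) enantiomer is assumed to be settled by anomalous-dispersion X-ray analysis of dibromide 15 made from a pilot sample.

Step 1
Reactants: 1 2-bromo-5-methylphenol
Product: 2 2-bromo-5-methylphenyl methanesulfonate
Conditions: MsCl, Et3N, CH2Cl2, 0 °C → rt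
Reagents that add atoms: methanesulfonyl chloride, CS(=O)(=O)Cl
Why: Sulfonylation of the phenol O–H with a sulfonyl chloride and an amine base is routine, and the resulting aryl mesylate is inert to Pd(dppf), to triflic acid and to cuprates while making its ring electron-poor.

Step 2
Reactants: 3 3-bromo-5-methylphenol; 2 2-bromo-5-methylphenyl methanesulfonate
Product: 5 3′-hydroxy-4,5′-dimethylbiphenyl-2-yl methanesulfonate, via arylboronic acid pinacol ester 4 (not isolated)
Conditions: 3, B2pin2, Pd(dppf)Cl2 (cat.), KOAc, 1,4-dioxane, 90 °C; then 2, aq K3PO4, 90 °C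
Reagents that add atoms: none
Why: One-pot Miyaura borylation and Suzuki–Miyaura coupling, in which Pd(dppf) inserts only into the C–Br bonds, so the free phenol and the aryl mesylate are carried through, and boron sits on the unhindered ring to avoid an ortho-oxygenated boronate prone to protodeboronation.

Step 3
Reactants: 5 3′-hydroxy-4,5′-dimethylbiphenyl-2-yl methanesulfonate
Product: 8 rac-5-methyl-2-(1-methyl-4-oxobicyclo[3.1.0]hex-2-en-2-yl)phenyl methanesulfonate (racemate), via C-protonated hydroxybenzenium ion 6 (not isolated), via O-protonated enone 7 (not isolated)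
Conditions: CF3SO3H (0.02 M), Ar, hν (λ ≥ 300 nm, Pyrex), −20 °C; then ice/aq NaHCO3
Reagents that add atoms: none
Why: Proposed new method: in CF3SO3H the phenol ring should be protonated at the carbon para to OH (the future C6) to give hydroxypentadienyl cation 6, the only species absorbing above 300 nm; its excited state bonds the two carbons flanking the new CH2 (future C1–C2), and the bicyclo[3.1.0]hexenyl cation so formed relaxes by a shift of that CH2 from the aryl-bearing carbon to the neighbouring ortho carbon (future C5–C6), giving O-protonated enone 7, which the quench releases as 8. The closest known reaction type is the photoisomerisation of C-protonated alkylphenols in strong acid to bicyclo[3.1.0]hex-3-en-2-ones, which has not been applied to an aryl-substituted phenol. The cyclopentenone ring is closed by a photochemically allowed disrotatory 4π electrocyclisation of the pentadienyl cation, and the final cyclopropane (C1–C5–C6) by a suprafacial [1,4]-sigmatropic walk of C6. C1 and C5 arise together and can only be cis at a three/five ring fusion, and since medium and substrate are achiral both enantiomers form equally. Two selectivities are required: protonation and excitation must stay on the phenol ring, which the mesylate secures by making the other ring a weak base, a poor donor for charge-transfer quenching and a non-nucleophile toward the cationic bicycle, and the walk must break the bond to the aryl-bearing carbon, which is favoured because the charge left there is benzylic (the para-methyl group of that ring helps), in line with the departure of the CH2 from the more substituted carbon in alkylphenols. Light filtered through Pyrex, low temperature and interruption before full conversion (unchanged 5 is recycled) should limit secondary photolysis of 7.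

Step 4
Reactants: 8 rac-5-methyl-2-(1-methyl-4-oxobicyclo[3.1.0]hex-2-en-2-yl)phenyl methanesulfonate
Product: 9 5-methyl-2-[(1S,5R)-1-methyl-4-oxobicyclo[3.1.0]hex-2-en-2-yl]phenyl methanesulfonate
Conditions: preparative chiral SFC, amylose tris(3,5-dimethylphenylcarbamate) phase, CO2/MeOH, 35 °C
Reagents that add atoms: none
Why: Resolution of a racemate by preparative chromatography on a polysaccharide chiral stationary phase creates no stereocentre and only selects the (1S,5R) enantiomer, which cannot racemise because C1 is quaternary and the C5–H is a cyclopropane bridgehead hydrogen that does not enolise.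

Step 5
Reactants: 9 5-methyl-2-[(1S,5R)-1-methyl-4-oxobicyclo[3.1.0]hex-2-en-2-yl]phenyl methanesulfonate
Product: 11 2-[(1S,2R,5R)-1,2-dimethyl-4-oxobicyclo[3.1.0]hexan-2-yl]-5-methylphenyl methanesulfonate, via trimethylsilyl enol ether 10 (not isolated)
Conditions: Me2CuLi (from CuI, MeLi), TMSCl, THF/Et2O, −78 → −20 °C; then 1 M HCl, THF, rt
Reagents that add atoms: lithium dimethylcuprate, [Li+].C[Cu-]C
Why: Conjugate addition of a Gilman cuprate accelerated by TMSCl, in which methyl should enter C2 from the convex face, anti to the C6 methylene that covers the other face of the enone, which sets C2 (R) with aryl syn to the cyclopropane, and the silyl enol ether is cleaved in the acidic work-up.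

Step 6
Reactants: 11 2-[(1S,2R,5R)-1,2-dimethyl-4-oxobicyclo[3.1.0]hexan-2-yl]-5-methylphenyl methanesulfonate
Product: 13 2-[(1S,2R,5R)-1,2-dimethylbicyclo[3.1.0]hexan-2-yl]-5-methylphenol, via hydrazone 12 (not isolated)
Conditions: N2H4·H2O, diethylene glycol, 120 °C; then KOH, 200 °C (−H2O); then aq NH4Cl, 0 °C
Reagents that add atoms: none
Why: Wolff–Kishner reduction in the Huang–Minlon variant is established for bicyclo[3.1.0]hexan-2-ones with the three-membered ring left intact, the hot hydroxide also hydrolyses the aryl sulfonate at sulfur, and no stereocentre is involved.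

Step 7
Reactants: 13 2-[(1S,2R,5R)-1,2-dimethylbicyclo[3.1.0]hexan-2-yl]-5-methylphenol
Product: 15 2,4-dibromo-6-[(1S,2R,5R)-1,2-dimethylbicyclo[3.1.0]hexan-2-yl]-3-methylphenol, via para-monobromide 14 (not isolated)
Conditions: NBS (2.1 equiv), NaHCO3, MeCN, 0 °C → rt, dark
Reagents that add atoms: N-bromosuccinimide, O=C1CCC(=O)N1Br
Why: Electrophilic aromatic bromination of a phenol, in which the para and the remaining ortho position are the only activated sites (para reacts first), and NBS buffered by bicarbonate generates no HBr that could open the cyclopropane toward the phenol oxygen.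

Compound list
1 | 2-bromo-5-methylphenol | Cc1ccc(Br)c(O)c1 | starting material
2 | 2-bromo-5-methylphenyl methanesulfonate | Cc1ccc(Br)c(OS(C)(=O)=O)c1 | intermediate
3 | 3-bromo-5-methylphenol | Cc1cc(O)cc(Br)c1 | starting material
4 | 3-methyl-5-(4,4,5,5-tetramethyl-1,3,2-dioxaborolan-2-yl)phenol (not isolated) | Cc1cc(O)cc(B2OC(C)(C)C(C)(C)O2)c1 | intermediate
5 | 3′-hydroxy-4,5′-dimethylbiphenyl-2-yl methanesulfonate (key-step precursor) | CS(=O)(=O)Oc1cc(C)ccc1-c1cc(C)cc(O)c1 | intermediate
6 | hydroxybenzenium ion of 5, protonated at the ring carbon para to OH (triflate salt in CF3SO3H, not isolated) | CS(=O)(=O)Oc1cc(C)ccc1C2=CC(=[OH+])C=C(C)C2 | intermediate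
7 | O-protonated form of enone 8 (racemic, triflate salt in CF3SO3H, not isolated; one enantiomer drawn) | CS(=O)(=O)Oc1cc(C)ccc1C2=CC(=[OH+])[C@@H]3C[C@]23C | intermediate
8 | rac-5-methyl-2-(1-methyl-4-oxobicyclo[3.1.0]hex-2-en-2-yl)phenyl methanesulfonate (racemate; the (1S,5R) enantiomer is drawn) | CS(=O)(=O)Oc1cc(C)ccc1C2=CC(=O)[C@@H]3C[C@]23C | intermediate
9 | 5-methyl-2-[(1S,5R)-1-methyl-4-oxobicyclo[3.1.0]hex-2-en-2-yl]phenyl methanesulfonate (single enantiomer) | CS(=O)(=O)Oc1cc(C)ccc1C2=CC(=O)[C@@H]3C[C@]23C | intermediate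
10 | 2-[(1S,2R,5R)-1,2-dimethyl-4-(trimethylsilyloxy)bicyclo[3.1.0]hex-3-en-2-yl]-5-methylphenyl methanesulfonate (not isolated) | CS(=O)(=O)Oc1cc(C)ccc1[C@]2(C)C=C(O[Si](C)(C)C)[C@@H]3C[C@@]32C | intermediate
11 | 2-[(1S,2R,5R)-1,2-dimethyl-4-oxobicyclo[3.1.0]hexan-2-yl]-5-methylphenyl methanesulfonate | CS(=O)(=O)Oc1cc(C)ccc1[C@]2(C)CC(=O)[C@@H]3C[C@@]32C | intermediate
12 | 2-[(1S,2R,5R)-4-hydrazinylidene-1,2-dimethylbicyclo[3.1.0]hexan-2-yl]-5-methylphenyl methanesulfonate (not isolated) | CS(=O)(=O)Oc1cc(C)ccc1[C@]2(C)CC(=NN)[C@@H]3C[C@@]32C | intermediate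
13 | 2-[(1S,2R,5R)-1,2-dimethylbicyclo[3.1.0]hexan-2-yl]-5-methylphenol | Cc1ccc([C@]2(C)CC[C@@H]3C[C@@]32C)c(O)c1 | intermediate
14 | 4-bromo-2-[(1S,2R,5R)-1,2-dimethylbicyclo[3.1.0]hexan-2-yl]-5-methylphenol (not isolated) | Cc1c(Br)cc([C@]2(C)CC[C@@H]3C[C@@]32C)c(O)c1 | intermediate
15 | 2,4-dibromo-6-[(1S,2R,5R)-1,2-dimethylbicyclo[3.1.0]hexan-2-yl]-3-methylphenol | Cc1c(Br)cc([C@]2(C)CC[C@@H]3C[C@@]32C)c(O)c1Br | target

Total step count: 7. Longest linear sequence: 7 steps (1 → 2 → 5 → 8 → 9 → 11 → 13 → 15); bromophenol 3 joins in step 2.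

Steps most likely to fail

1. Step 3 (the labelled step). The excited cation may decay by charge transfer from the second ring instead of closing, or protonation may spread to the ortho carbons. The CH2 may also walk toward the methyl-bearing side, or 7 may be photolysed further, so that little 8 accumulates. The fallback uses known chemistry, sets out from bromide 2 and comes back to the route at 8. Commercial 3-methylcyclopent-2-en-1-one (CC1=CC(=O)CC1) is cyclopropanated with dimethylsulfoxonium methylide (Corey–Chaykovsky; Me3S(O)I, NaH, DMSO) to rac-5-methylbicyclo[3.1.0]hexan-2-one F1. Dehydrogenation with IBX (DMSO, 75 °C) should give rac-5-methylbicyclo[3.1.0]hex-3-en-2-one F2. Bromide 2 is converted by Miyaura borylation (B2pin2, Pd(dppf)Cl2, KOAc) into 5-methyl-2-(4,4,5,5-tetramethyl-1,3,2-dioxaborolan-2-yl)phenyl methanesulfonate F3. Rhodium-catalysed 1,4-addition of F3 to F2 ([Rh(cod)OH]2, dioxane/H2O, 60 °C) should give rac-5-methyl-2-(1-methyl-4-oxobicyclo[3.1.0]hexan-2-yl)phenyl methanesulfonate F4, with aryl anti to C6. A second IBX dehydrogenation of F4 gives 8, which enters step 4.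

2. Step 5. Addition at the congested C2 (quaternary C1 next to it, ortho-substituted aryl on it) may be slow, may open the cyclopropane through electron transfer, or may lose facial selectivity. The fallback sets out from 9 and comes back at 13. Luche reduction (NaBH4, CeCl3, MeOH), with hydride entering anti to C6, should give 2-[(1S,4S,5R)-4-hydroxy-1-methylbicyclo[3.1.0]hex-2-en-2-yl]-5-methylphenyl methanesulfonate F5, its OH syn to C6. Esterification with picolinic acid (EDC, DMAP) gives (1S,4S,5R)-2-[2-(methanesulfonyloxy)-4-methylphenyl]-1-methylbicyclo[3.1.0]hex-2-en-4-yl pyridine-2-carboxylate F6. Copper-mediated anti-SN2′ substitution (MeMgBr, CuBr·SMe2, THF, −40 °C) delivers methyl to C2 on the face opposite the leaving group, hence anti to C6, giving 2-[(1S,2R,5S)-1,2-dimethylbicyclo[3.1.0]hex-3-en-2-yl]-5-methylphenyl methanesulfonate F7. Diimide reduction (TsNHNH2, NaOAc) of the ring alkene gives 2-[(1S,2R,5R)-1,2-dimethylbicyclo[3.1.0]hexan-2-yl]-5-methylphenyl methanesulfonate F8. Hydrolysis of the sulfonate (KOH, MeOH/H2O, reflux) then gives 13.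

3. Step 7. Traces of acid may open the now electron-rich cyclopropane toward the neighbouring phenol oxygen (cyclic ether formation), and the second bromination at the flanked ortho position may stall. The fallback sets out from 11 and comes back at 15; it brominates while the cyclopropane is still deactivated by the C4 carbonyl. Sulfonate hydrolysis (KOH, MeOH/H2O, 60 °C) gives (1S,2R,5R)-2-(2-hydroxy-4-methylphenyl)-1,2-dimethylbicyclo[3.1.0]hexan-4-one F9. NBS (2.1 equiv, MeCN) brominates it via (1S,2R,5R)-2-(5-bromo-2-hydroxy-4-methylphenyl)-1,2-dimethylbicyclo[3.1.0]hexan-4-one F10 to (1S,2R,5R)-2-(3,5-dibromo-2-hydroxy-4-methylphenyl)-1,2-dimethylbicyclo[3.1.0]hexan-4-one F11. Its hydrazone, (1S,2R,5R)-2-(3,5-dibromo-2-hydroxy-4-methylphenyl)-1,2-dimethylbicyclo[3.1.0]hexan-4-one hydrazone F12, is reduced at room temperature (KOt-Bu, DMSO, low-temperature Wolff–Kishner) to 15 with the aryl bromides left in place.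

Further compounds
F1 | step 3 | rac-5-methylbicyclo[3.1.0]hexan-2-one (one enantiomer drawn) | C1CC(=O)[C@@H]2C[C@]12C
F2 | step 3 | rac-5-methylbicyclo[3.1.0]hex-3-en-2-one (one enantiomer drawn) | C1=CC(=O)[C@@H]2C[C@]12C
F3 | step 3 | 5-methyl-2-(4,4,5,5-tetramethyl-1,3,2-dioxaborolan-2-yl)phenyl methanesulfonate | CS(=O)(=O)Oc1cc(C)ccc1B1OC(C)(C)C(C)(C)O1
F4 | step 3 | rac-5-methyl-2-(1-methyl-4-oxobicyclo[3.1.0]hexan-2-yl)phenyl methanesulfonate, aryl anti to C6 (one enantiomer drawn) | CS(=O)(=O)Oc1cc(C)ccc1[C@H]2CC(=O)[C@@H]3C[C@]23C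
F5 | step 5 | 2-[(1S,4S,5R)-4-hydroxy-1-methylbicyclo[3.1.0]hex-2-en-2-yl]-5-methylphenyl methanesulfonate | CS(=O)(=O)Oc1cc(C)ccc1C2=C[C@H](O)[C@@H]3C[C@]23C
F6 | step 5 | (1S,4S,5R)-2-[2-(methanesulfonyloxy)-4-methylphenyl]-1-methylbicyclo[3.1.0]hex-2-en-4-yl pyridine-2-carboxylate | CS(=O)(=O)Oc1cc(C)ccc1C2=C[C@H](OC(=O)c4ccccn4)[C@@H]3C[C@]23C
F7 | step 5 | 2-[(1S,2R,5S)-1,2-dimethylbicyclo[3.1.0]hex-3-en-2-yl]-5-methylphenyl methanesulfonate | CS(=O)(=O)Oc1cc(C)ccc1[C@]2(C)C=C[C@@H]3C[C@@]32C
F8 | step 5 | 2-[(1S,2R,5R)-1,2-dimethylbicyclo[3.1.0]hexan-2-yl]-5-methylphenyl methanesulfonate | CS(=O)(=O)Oc1cc(C)ccc1[C@]2(C)CC[C@@H]3C[C@@]32C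
F9 | step 7 | (1S,2R,5R)-2-(2-hydroxy-4-methylphenyl)-1,2-dimethylbicyclo[3.1.0]hexan-4-one | Cc1ccc([C@]2(C)CC(=O)[C@@H]3C[C@@]32C)c(O)c1
F10 | step 7 | (1S,2R,5R)-2-(5-bromo-2-hydroxy-4-methylphenyl)-1,2-dimethylbicyclo[3.1.0]hexan-4-one | Cc1c(Br)cc([C@]2(C)CC(=O)[C@@H]3C[C@@]32C)c(O)c1
F11 | step 7 | (1S,2R,5R)-2-(3,5-dibromo-2-hydroxy-4-methylphenyl)-1,2-dimethylbicyclo[3.1.0]hexan-4-one | Cc1c(Br)cc([C@]2(C)CC(=O)[C@@H]3C[C@@]32C)c(O)c1Br
F12 | step 7 | (1S,2R,5R)-2-(3,5-dibromo-2-hydroxy-4-methylphenyl)-1,2-dimethylbicyclo[3.1.0]hexan-4-one hydrazone | Cc1c(Br)cc([C@]2(C)CC(=NN)[C@@H]3C[C@@]32C)c(O)c1Br
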